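Moles per litre per hour was my unit, not percent. These were the flasks, the runs and the questions.

| setting | zeta | epsilon | violet | grey | amber |
|---|---|---|---|---|---|
| electrophile | 0.50 M | 0.50 M | 0.50 M | 0.50 M | 0.50 M |
| protonated nucleophile | 0.25 M | 1.3 M | 0.450 M | 1.80 M | 0.900 M |
| gas | 63 mM (held) | 63 mM (held) | 63 mM (held) | 63 mM (held) | 63 mM (held) |
| remark | run made earlier | run made earlier |  |  |  |
| time |  |  | 2.5 h | 2.5 h | 2.5 h |

| run | time / min | electrophile / % | product / % |
|---|---|---|---|
| zeta | 8.00 | 100.9 | 0.1 |
| zeta | 15.0 | 99.0 | 0.6 |
| zeta | 30.0 | 99.2 | 1.2 |
| zeta | 60.0 | 97.6 | 2.6 |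
| zeta | 120 | 92.6 | 7.5 |
| epsilon | 10.0 | 99.6 | 0 |
| epsilon | 25.0 | 98.8 | 1.2 |
| epsilon | 50.0 | 97.9 | 2.8 |
| epsilon | 80.0 | 95.1 | 5.2 |
| epsilon | 120 | 92.3 | 7.3 |

(readings scatter by 0.5 percentage points)

* part of the electrophile that has reacted at the end, violet
* part of the electrophile that has reacted at the end, grey
* part of the electrophile that has reacted at the end, amber
* what raising the concentration of protonated nucleophile from its lowest to its highest value here does to the part of the electrophile that has reacted (changes below 5 percentage points count as none) (no change / it falls / it rises)

- at the start none of the gas is in solution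

At their last readings the zeta run held 7.5 % product and the epsilon run 7.3 %. That gap lay within the scatter of 0.5 percentage points, though protonated nucleophile went from 0.25 M to 1.3 M. So I read the rate as zero order in protonated nucleophile over that range. Violet and amber lay inside it, and grey, at 1.80 M, lay above it. The two readings averaged 7.40 %. Product concentration made, divided by the time taken, gave 0.0185 M h⁻¹; I called this the molar output.

The zeta run rose from 2.6 % at 60.0 min to 7.5 % at 120 min, so the rate was climbing. Molar output held flat to 2.5 h therefore gave my lower bound, 9.25 %. For the upper bound I let product grow with the square of time, which gave 11.6 %. The zeta readings showed a power of 1.53, which tightened my estimate to 10.4 %.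

The forecast, 10.5 % for violet, 10.5 % for grey and 10.5 % for amber with no change, stood inside my bracket on the ground that “The rate is therefore effectively zero order in this species”.

The flasks gave 9.66 % for violet, 9.88 % for amber and 10.3 % for grey, inside the bracket. The change of 0.64 points counts as no change.

    electrophile + nucleophile → acid set free + product (k = 3.93 × 10⁻⁴ M⁻¹ s⁻¹)
    nucleophile + acid set free ⇌ protonated nucleophile, settled at all times (K = 5200 M⁻¹)
    acid set free + free base ⇌ salt of the base, settled at all times (K = 1.10 × 10⁶ M⁻¹)
    nucleophile ⇌ dormant form (K = 0.495, k = 3.13 × 10⁻⁴ s⁻¹)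
    gas ⇌ free base, rate k5*(csat - [free base]) (kL = 2.72 × 10⁻⁴ s⁻¹)

The hold-up by the gas crossing over to free base was part of what held violet back, together with the early hour of the reading: without the hold-up violet reached 49.8 %, not 9.66 %. Each product called for two free base, one to free the nucleophile it used and one for the acid set free, and the nucleophile and dormant form standing in violet took some besides. So the crossing allowed a molar output of about 0.0308 M h⁻¹, and the 0.0185 M h⁻¹ read from the runs stayed below it. Violet ran at 0.0193 M h⁻¹. A neighbour flask, the same as violet but with 2.0 M of electrophile, reacted 3.60 %, yet its molar output rose to 0.0288 M h⁻¹.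

All runs are simulated for an exercise.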